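The δ-lactone is opened at two bonds, C4–C4a and O2–C3. Because the carboxyl carbon C1 and the benzylic C4 sit ortho on the benzene ring, and O2 and C4 share C3, the heterocycle is the formal oxyarylation product of a C=C bond; because C3 carries a chain, that alkene can be the terminal double bond of a 1,3-diene. The key step is an enantioselective palladium-catalysed heteroannulation (Heck/Tsuji–Trost cascade) of 2-bromo-4,6-dimethoxybenzoic acid with (E)-trideca-10,12-dien-5-one: one operation forms the aryl–CH2 bond, the carboxylate O–CH bond, the lactone ring and the C3 stereocentre. Alkene hydrogenation and cleavage of the 8-O-methyl ether finish the synthesis.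

Key step: step 6

Remark: ring atoms are numbered as in isochroman-1-one (C1 lactone carbonyl, O2, C3, C4, C4a–C8a), and the target is (3R). The antipode of the chiral ligand in step 6 is taken to be the one that a ligand screen shows to give the 3S lactone 11; this is an experimental choice, not a prediction.

Step 1
Reactants: 1 ε-caprolactone (oxepan-2-one); 2 n-butyllithium
Product: 3 1-hydroxydecan-6-one
Conditions: n-BuLi (1.0 equiv, slow addition), THF, −78 °C; AcOH quench at −78 °C
Reagents that add atoms: none
Why: Mono-addition of an organolithium to a lactone (nucleophilic acyl substitution with ring opening); slow addition of one equivalent at −78 °C and a cold acidic quench should keep a second addition to the new ketone in check.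

Step 2
Reactants: 3 1-hydroxydecan-6-one
Product: 4 6-oxodecanal
Conditions: Dess–Martin periodinane, CH2Cl2, 0 °C to rt
Reagents that add atoms: none
Why: Dess–Martin oxidation should take the primary alcohol to the aldehyde under near-neutral, non-enolising conditions, which the 1,6-keto aldehyde needs to escape intramolecular aldol condensation.

Step 3
Reactants: 4 6-oxodecanal; 5 diethyl allylphosphonate
Product: 6 (E)-trideca-10,12-dien-5-one
Conditions: 5, n-BuLi, THF, −78 °C; HMPA; then 4, −78 °C to rt
Reagents that add atoms: none
Why: Horner–Wadsworth–Emmons-type olefination with the lithiated allylphosphonate, in which α-attack on the aldehyde (the ketone is much slower at −78 °C) and phosphate elimination in the presence of HMPA should give the terminal (E)-1,3-diene.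

Step 4
Reactants: 7 1-bromo-3,5-dimethoxybenzene
Product: 9 2-bromo-4,6-dimethoxybenzaldehyde, via iminium chloride 8 (not isolated)
Conditions: POCl3, DMF, 0 to 90 °C; then ice/water
Reagents that add atoms: N,N-dimethylformamide, CN(C)C=O (formyl carbon); water, O (carbonyl oxygen)
Why: Vilsmeier–Haack formylation, in which the chloroiminium electrophile should attack C2 (ortho to one OMe and para to the other, whereas C4 between both OMe groups is more hindered) and the iminium salt 8 is hydrolysed on aqueous work-up.

Step 5
Reactants: 9 2-bromo-4,6-dimethoxybenzaldehyde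
Product: 10 2-bromo-4,6-dimethoxybenzoic acid
Conditions: NaClO2, NaH2PO4, 2-methyl-2-butene, t-BuOH/H2O, rt
Reagents that add atoms: sodium chlorite, [Na+].[O-]Cl=O
Why: Pinnick oxidation should convert the aldehyde into the acid without touching the aryl bromide, while the alkene scavenger removes HOCl and so protects the electron-rich ring from chlorination.

Step 6
Reactants: 10 2-bromo-4,6-dimethoxybenzoic acid; 6 (E)-trideca-10,12-dien-5-one
Product: 11 (3S)-6,8-dimethoxy-3-[(1E)-7-oxoundec-1-en-1-yl]-3,4-dihydro-1H-isochromen-1-one
Conditions: Pd2(dba)3·CHCl3 (2.5 mol%), chiral sulfinamide monophosphine (Sadphos class, 10 mol%), K2CO3 (1.5 equiv), 6 (1.5 equiv), 1,4-dioxane, 80 °C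
Reagents that add atoms: none
Why: Oxidative addition of Pd(0) into the C–Br bond of 10 and carbopalladation of the terminal, unsubstituted C12=C13 bond of 6 place the aryl group on C13 (the future C4) and give a syn-η3-allylpalladium carboxylate; C–O bond formation between the ortho carboxylate oxygen and the allyl terminus next to the new CH2 (the future C3) closes the lactone and returns Pd(0). The reaction type is the palladium-catalysed heteroannulation of 1,3-dienes by ortho-functionalised aryl halides (Larock-type Heck/Tsuji–Trost cascade), which is known for ortho-halobenzoic acids and is run here with a chiral monophosphine as in its enantioselective variants. The ring closes as a 6-exo allylic substitution, since attack at the distal allyl terminus would require an eight-membered lactone. C3 is the only new stereocentre and is under catalyst control: the chiral ligand on palladium should differentiate the two faces of the allyl unit in the C–O bond-forming event, and the ligand antipode is selected for 3S. The step needs 1,2- rather than 1,4-oxyarylation, insertion at the terminal rather than the internal alkene and cyclisation faster than β-hydride elimination; ring size secures the first, the steric difference between the two diene termini the second, and the carboxylate held ortho to the new CH2 the third. The (E)-alkene follows from the syn-allyl geometry, and the remote ketone, the aryl ethers and the mild carbonate base should not interfere.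

Step 7
Reactants: 11 (3S)-6,8-dimethoxy-3-[(1E)-7-oxoundec-1-en-1-yl]-3,4-dihydro-1H-isochromen-1-one
Product: 12 (3R)-6,8-dimethoxy-3-(7-oxoundecyl)-3,4-dihydro-1H-isochromen-1-one
Conditions: H2 (1 atm), RhCl(PPh3)3 (5 mol%), toluene/EtOH 1:1, rt
Reagents that add atoms: none
Why: Homogeneous hydrogenation with Wilkinson's catalyst should saturate the disubstituted alkene without hydrogenolysis of the allylic C3–O bond or reduction of the ketone; no bond at C3 is touched, and the descriptor changes from S to R only because the CIP priorities change.

Step 8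
Reactants: 12 (3R)-6,8-dimethoxy-3-(7-oxoundecyl)-3,4-dihydro-1H-isochromen-1-one
Product: 14 (3R)-8-hydroxy-6-methoxy-3-(7-oxoundecyl)-3,4-dihydro-1H-isochromen-1-one, via aryl dichloroborinate 13 (not isolated)
Conditions: BCl3 (1 M in CH2Cl2, 2.5 equiv), CH2Cl2, −78 to 0 °C; then water
Reagents that add atoms: none
Why: Chelation-controlled Lewis-acid ether cleavage, in which BCl3 bound between the lactone C1=O and the peri 8-OMe oxygen should deliver chloride to that methyl group only (the 6-OMe has no chelating neighbour), and aqueous work-up hydrolyses 13 to the hydrogen-bonded phenol.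

Compound list
1 | ε-caprolactone (oxepan-2-one) | O=C1CCCCCO1 | starting material
2 | n-butyllithium | [Li]CCCC | starting material
3 | 1-hydroxydecan-6-one | CCCCC(=O)CCCCCO | intermediate
4 | 6-oxodecanal | CCCCC(=O)CCCCC=O | intermediate
5 | diethyl allylphosphonate | C=CCP(=O)(OCC)OCC | starting material
6 | (E)-trideca-10,12-dien-5-one | CCCCC(=O)CCCC/C=C/C=C | intermediate
7 | 1-bromo-3,5-dimethoxybenzene | COc1cc(Br)cc(OC)c1 | starting material
8 | (2-bromo-4,6-dimethoxybenzylidene)dimethyliminium chloride | COc1cc(Br)c(C=[N+](C)C)c(OC)c1.[Cl-] | intermediate (not isolated)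
9 | 2-bromo-4,6-dimethoxybenzaldehyde | COc1cc(Br)c(C=O)c(OC)c1 | intermediate
10 | 2-bromo-4,6-dimethoxybenzoic acid | COc1cc(Br)c(C(=O)O)c(OC)c1 | intermediate
11 | (3S)-6,8-dimethoxy-3-[(1E)-7-oxoundec-1-en-1-yl]-3,4-dihydro-1H-isochromen-1-one | CCCCC(=O)CCCC/C=C/[C@@H]1Cc2cc(OC)cc(OC)c2C(=O)O1 | intermediate
12 | (3R)-6,8-dimethoxy-3-(7-oxoundecyl)-3,4-dihydro-1H-isochromen-1-one | CCCCC(=O)CCCCCC[C@@H]1Cc2cc(OC)cc(OC)c2C(=O)O1 | intermediate
13 | (3R)-6-methoxy-1-oxo-3-(7-oxoundecyl)-3,4-dihydro-1H-isochromen-8-yl dichloroborinate | CCCCC(=O)CCCCCC[C@@H]1Cc2cc(OC)cc(OB(Cl)Cl)c2C(=O)O1 | intermediate (not isolated)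
14 | (3R)-8-hydroxy-6-methoxy-3-(7-oxoundecyl)-3,4-dihydro-1H-isochromen-1-one | CCCCC(=O)CCCCCC[C@@H]1Cc2cc(OC)cc(O)c2C(=O)O1 | target

Total step count: 8
Longest linear sequence: 6 steps (steps 1, 2, 3, 6, 7, 8); the aryl branch (steps 4, 5) joins at step 6.

Steps most likely to fail

1. Step 6. What may go wrong:
- the ligand may discriminate the allyl faces poorly when a carboxylate is the terminating nucleophile;
- the ee may erode through Pd(0) re-ionisation of the allylic lactone;
- β-hydride elimination may divert the allyl intermediate to Heck trienes;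
- the electron-rich, 2,6-disubstituted acid may protodecarboxylate.

Fallback, from 10 back to the route at 12: the two bonds are formed without a stereocentre and C3 is set afterwards by hydrogenation. Commercial non-8-ynoic acid is converted (CDI; MeNHOMe·HCl) into N-methoxy-N-methylnon-8-ynamide F1, and n-BuMgCl (2.2 equiv, THF, 0 °C) should give tridec-12-yn-5-one F2. Ethylene glycol/TsOH (toluene, Dean–Stark) protects the ketone as 2-butyl-2-(oct-7-yn-1-yl)-1,3-dioxolane F3. Sonogashira coupling of 10 with F3 and in situ 6-endo-dig lactonisation (Pd/C, PPh3, CuI, Et3N, EtOH, 80 °C) should give the isocoumarin 3-[6-(2-butyl-1,3-dioxolan-2-yl)hexyl]-6,8-dimethoxy-1H-isochromen-1-one F4. Enantioselective hydrogenation of its C3=C4 bond with a chiral Ru–NHC catalyst should give (3R)-3-[6-(2-butyl-1,3-dioxolan-2-yl)hexyl]-6,8-dimethoxy-3,4-dihydro-1H-isochromen-1-one F5. PPTS in acetone/water removes the ketal and returns 12.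

2. Step 3. What may go wrong:
- the strongly basic carbanion may enolise the 1,6-keto aldehyde and trigger intramolecular aldol condensation;
- the allyl anion may attack through its γ-carbon;
- the E-selectivity may be incomplete.

Fallback, from 4 back to the route at 6: base-free, aldehyde-selective allylboration with pinacol (E)-[3-(trimethylsilyl)allyl]boronate (CH2Cl2, rt) should give, through a chair transition state, anti-10-[(4,4,5,5-tetramethyl-1,3,2-dioxaborolan-2-yl)oxy]-11-(trimethylsilyl)tridec-12-en-5-one F6. Triethanolamine work-up hydrolyses it to anti-10-hydroxy-11-(trimethylsilyl)tridec-12-en-5-one F7. Acid-promoted anti Peterson elimination (cat. H2SO4, THF, rt) should then give 6 with E geometry.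

3. Step 1. What may go wrong:
- a second addition of n-BuLi to the ketone as it is released would give a tertiary alcohol;
- the lactone may enolise.

Fallback, from 1 back to the route at 3: ring opening with MeNHOMe·HCl/i-PrMgCl (THF, −20 °C) should give the Weinreb amide 6-hydroxy-N-methoxy-N-methylhexanamide F8. Its chelated tetrahedral adduct with n-BuMgCl (2.2 equiv, THF, 0 °C) cannot over-add and should release 3 on work-up.

Further compounds
F1 | step 6 | N-methoxy-N-methylnon-8-ynamide | C#CCCCCCCC(=O)N(C)OC
F2 | step 6 | tridec-12-yn-5-one | CCCCC(=O)CCCCCCC#C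
F3 | step 6 | 2-butyl-2-(oct-7-yn-1-yl)-1,3-dioxolane | CCCCC1(CCCCCCC#C)OCCO1
F4 | step 6 | 3-[6-(2-butyl-1,3-dioxolan-2-yl)hexyl]-6,8-dimethoxy-1H-isochromen-1-one | CCCCC1(CCCCCCC2=Cc3cc(OC)cc(OC)c3C(=O)O2)OCCO1
F5 | step 6 | (3R)-3-[6-(2-butyl-1,3-dioxolan-2-yl)hexyl]-6,8-dimethoxy-3,4-dihydro-1H-isochromen-1-one | CCCCC1(CCCCCC[C@@H]2Cc3cc(OC)cc(OC)c3C(=O)O2)OCCO1
F6 | step 3 | anti-10-[(4,4,5,5-tetramethyl-1,3,2-dioxaborolan-2-yl)oxy]-11-(trimethylsilyl)tridec-12-en-5-one (racemic, one enantiomer drawn) | CCCCC(=O)CCCC[C@H](OB1OC(C)(C)C(C)(C)O1)[C@H]([Si](C)(C)C)C=C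
F7 | step 3 | anti-10-hydroxy-11-(trimethylsilyl)tridec-12-en-5-one (racemic, one enantiomer drawn) | CCCCC(=O)CCCC[C@H](O)[C@H]([Si](C)(C)C)C=C
F8 | step 1 | 6-hydroxy-N-methoxy-N-methylhexanamide | CON(C)C(=O)CCCCCO
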